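Ring A carries O1 on C8a and the C4 carbonyl on the adjacent C4a, flanked by the C5 oxygen: an ortho-hydroxyaryl ketone. Both bonds to ring A (O1–C8a and C4–C4a) are therefore made at once by letting a 3-alkoxyaryne insert into the C–O bond of a carboxylic acid. The aryne comes from a symmetric phloroglucinol-derived silyl triflate with the prenyl group fixed between two protected oxygens. The acid is a trans-dioxolane (syn-diol acetonide) carrying ring B, made from L-tartrate, with C3 final and C2 awaiting inversion. Acetonide removal, Mitsunobu closure of ring C and loss of the protecting groups finish the synthesis.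

Key step: step 14

Abbreviations: MOM = methoxymethyl; prenyl = 3-methylbut-2-en-1-yl; geranyl = (2E)-3,7-dimethylocta-2,6-dien-1-yl. Flavanonol numbering is used (O1, C2, C3, C4, C4a, C5 to C8, C8a).

Assumption: the target is read as the (2R,3R) 2,3-trans dihydroflavonol; the dioxolane acid must then be (4R,5S), the trans-dioxolane that natural L-tartaric acid provides.

Step 1
Reactants: 1 phloroglucinol
Product: 2 3,5-bis(methoxymethoxy)phenol
Conditions: MOMCl (2.0 equiv), iPr2NEt (2.5 equiv), DMF, 0 °C to rt; chromatographic separation from mono- and tris-ethers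
Reagents that add atoms: chloromethyl methyl ether, COCCl
Why: Statistical Williamson-type O-alkylation of three equivalent phenols should give the bis-ether as a separable component, and the cheap starting material makes the loss to mono- and tris-ethers acceptable in the first step.

Step 2
Reactants: 2 3,5-bis(methoxymethoxy)phenol
Product: 3 triisopropyl[3,5-bis(methoxymethoxy)phenoxy]silane
Conditions: TIPSCl (1.2 equiv), imidazole (2.5 equiv), DMF, rt
Reagents that add atoms: chlorotriisopropylsilane, CC(C)[Si](Cl)(C(C)C)C(C)C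
Why: Silyl ether formation masks the remaining phenol with a bulky, non-directing group that tolerates butyllithium, so that only the two acetal ethers steer the next metalation.

Step 3
Reactants: 3 triisopropyl[3,5-bis(methoxymethoxy)phenoxy]silane; 4 prenyl bromide
Product: 6 triisopropyl[3,5-bis(methoxymethoxy)-4-prenylphenoxy]silane, via aryllithium 5 (not isolated)
Conditions: n-BuLi (1.2 equiv), THF, 0 °C; CuI (10 mol%), then 4, −78 °C to rt
Reagents that add atoms: none
Why: Directed ortho-metalation should occur at the one position flanked by two methoxymethoxy groups, and copper-assisted allylation of the aryllithium at the primary carbon of prenyl bromide should give the symmetric 4-prenyl arene.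

Step 4
Reactants: 6 triisopropyl[3,5-bis(methoxymethoxy)-4-prenylphenoxy]silane
Product: 7 3,5-bis(methoxymethoxy)-4-prenylphenol
Conditions: Bu4NF (1.1 equiv), THF, 0 °C; aq. NH4Cl
Reagents that add atoms: none
Why: Fluoride-induced desilylation, driven by the strong Si–F bond, should free the phenol without touching the acetal ethers or the alkene.

Step 5
Reactants: 7 3,5-bis(methoxymethoxy)-4-prenylphenol
Product: 8 3,5-bis(methoxymethoxy)-4-prenylphenyl N-isopropylcarbamate
Conditions: iPrNCO (1.5 equiv), Et3N (0.2 equiv), CH2Cl2, rt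
Reagents that add atoms: isopropyl isocyanate, CC(C)N=C=O
Why: Base-catalysed addition of the phenol to the isocyanate (carbamoylation) installs a group that directs ortho-metalation strongly once N-silylated and that is later removed without acid.

Step 6
Reactants: 8 3,5-bis(methoxymethoxy)-4-prenylphenyl N-isopropylcarbamate
Product: 12 3,5-bis(methoxymethoxy)-4-prenyl-2-(trimethylsilyl)phenyl N-isopropylcarbamate, via N-silyl carbamate 9 (not isolated), via ortho-lithiated carbamate 10 (not isolated), via bis-silyl carbamate 11 (not isolated)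
Conditions: TMSOTf (1.1 equiv), TMEDA (1.1 equiv), Et2O, 0 °C to rt; n-BuLi (2 equiv), TMEDA (2 equiv), −78 °C; TMSCl (3 equiv), −78 °C to rt; aq. NaHCO3
Reagents that add atoms: chlorotrimethylsilane, C[Si](C)(C)Cl
Why: Carbamate-directed ortho-metalation after in situ N-silylation, which suppresses the anionic Fries shift at −78 °C, should lithiate one of the two equivalent positions between the carbamate and a methoxymethoxy group; TMSCl then silylates carbon and the labile N–Si bond is lost on work-up.

Step 7
Reactants: 12 3,5-bis(methoxymethoxy)-4-prenyl-2-(trimethylsilyl)phenyl N-isopropylcarbamate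
Product: 14 3,5-bis(methoxymethoxy)-4-prenyl-2-(trimethylsilyl)phenyl trifluoromethanesulfonate, via silylphenol 13 (not isolated)
Conditions: DBU (1.5 equiv), Et2NH (1.2 equiv), MeCN, 40 °C; then PhNTf2 (1.5 equiv), rt
Reagents that add atoms: N-phenylbis(trifluoromethanesulfonimide), O=S(=O)(N(c1ccccc1)S(=O)(=O)C(F)(F)F)C(F)(F)F
Why: E1cB cleavage of the secondary carbamate by DBU expels the phenoxide and isopropyl isocyanate, which diethylamine traps as a urea, and the phenoxide is O-sulfonylated in the same flask to the ortho-silylaryl triflate.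

Step 8
Reactants: 15 resorcinol
Product: 16 1,3-bis(methoxymethoxy)benzene
Conditions: MOMCl (2.4 equiv), iPr2NEt (3 equiv), CH2Cl2, 0 °C to rt
Reagents that add atoms: chloromethyl methyl ether, COCCl
Why: Exhaustive Williamson-type O-alkylation of both phenols gives the acetal ethers that direct the two later metalations on ring B.

Step 9
Reactants: 16 1,3-bis(methoxymethoxy)benzene; 17 geranyl bromide
Product: 19 2-geranyl-1,3-bis(methoxymethoxy)benzene, via aryllithium 18 (not isolated)
Conditions: n-BuLi (1.1 equiv), THF, 0 °C; CuI (10 mol%), then 17, −78 °C to rt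
Reagents that add atoms: none
Why: Directed ortho-metalation at C2 between the two methoxymethoxy groups, followed by copper-assisted allylation at the primary carbon of geranyl bromide, should install the side chain with its E double bond unchanged.

Step 10
Reactants: 20 dimethyl (4R,5R)-2,2-dimethyl-1,3-dioxolane-4,5-dicarboxylate
Product: 21 (4R,5R)-5-(methoxycarbonyl)-2,2-dimethyl-1,3-dioxolane-4-carboxylic acid
Conditions: KOH (1.0 equiv), MeOH, 0 °C to rt; aq. HCl to pH 2, 0 °C
Reagents that add atoms: potassium hydroxide, [K+].[OH-]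
Why: Saponification with one equivalent of hydroxide should stop at the monoacid because the two esters are homotopic and the first carboxylate retards the second hydrolysis; neither stereocentre is touched.

Step 11
Reactants: 21 (4R,5R)-5-(methoxycarbonyl)-2,2-dimethyl-1,3-dioxolane-4-carboxylic acid
Product: 22 4-(1,3-dioxoisoindolin-2-yl) 5-methyl (4R,5R)-2,2-dimethyl-1,3-dioxolane-4,5-dicarboxylate
Conditions: N-hydroxyphthalimide (1.05 equiv), DIC (1.1 equiv), DMAP (5 mol%), CH2Cl2, rt
Reagents that add atoms: N-hydroxyphthalimide, O=C1c2ccccc2C(=O)N1O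
Why: Carbodiimide (Steglich-type) esterification gives the redox-active ester; the centre it activates is erased in the next step, and the centre next to the methyl ester, the future C3, is not involved.

Step 12
Reactants: 19 2-geranyl-1,3-bis(methoxymethoxy)benzene; 22 4-(1,3-dioxoisoindolin-2-yl) 5-methyl (4R,5R)-2,2-dimethyl-1,3-dioxolane-4,5-dicarboxylate
Product: 25 methyl (4R,5S)-5-[3-geranyl-2,4-bis(methoxymethoxy)phenyl]-2,2-dimethyl-1,3-dioxolane-4-carboxylate, via aryllithium 23 (not isolated), via arylzinc chloride 24 (not isolated)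
Conditions: 19 (2.5 equiv), n-BuLi (2.5 equiv), THF, 0 °C; ZnCl2 (2.6 equiv), 0 °C to rt; then 22 (1.0 equiv), NiCl2(dme) (20 mol%), 4,4'-di-tert-butyl-2,2'-bipyridine (40 mol%), THF/DMF, rt
Reagents that add atoms: none
Why: Nickel-catalysed decarboxylative Negishi-type arylation of a redox-active ester: electron transfer releases CO2 and a dioxolan-4-yl radical that aryl-nickel captures on the face away from the neighbouring ester, so the benzylic centre is set trans (5S) while C4, the future C3, is inherited unchanged from L-tartrate.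

Step 13
Reactants: 25 methyl (4R,5S)-5-[3-geranyl-2,4-bis(methoxymethoxy)phenyl]-2,2-dimethyl-1,3-dioxolane-4-carboxylate
Product: 26 (4R,5S)-5-[3-geranyl-2,4-bis(methoxymethoxy)phenyl]-2,2-dimethyl-1,3-dioxolane-4-carboxylic acid
Conditions: LiOH·H2O (2 equiv), THF/MeOH/H2O, 0 °C to rt; cold 0.5 M HCl to pH 4
Reagents that add atoms: lithium hydroxide, [Li+].[OH-]
Why: Saponification of the methyl ester; the trans-dioxolane is the thermodynamically preferred arrangement, so the enolisable centre is not at risk, and careful acidification keeps the ketal and the acetal ethers intact.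

Step 14
Reactants: 14 3,5-bis(methoxymethoxy)-4-prenyl-2-(trimethylsilyl)phenyl trifluoromethanesulfonate; 26 (4R,5S)-5-[3-geranyl-2,4-bis(methoxymethoxy)phenyl]-2,2-dimethyl-1,3-dioxolane-4-carboxylic acid
Product: 28 [(4R,5S)-5-[3-geranyl-2,4-bis(methoxymethoxy)phenyl]-2,2-dimethyl-1,3-dioxolan-4-yl][6-hydroxy-2,4-bis(methoxymethoxy)-3-prenylphenyl]methanone, via aryne 27 (not isolated)
Conditions: 26 (1.0 equiv), 14 (1.5 equiv, added in portions), CsF (4 equiv), THF, 125 °C, sealed tube; aq. NH4Cl
Reagents that add atoms: none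
Why: Fluoride attacks silicon in 14 and triflate leaves, releasing aryne 27; the carboxylate of 26 adds through oxygen to the aryne carbon remote from the C5 methoxymethoxy group (the future C8a), the C4a aryl anion so formed attacks the neighbouring ester carbonyl through a four-membered transition state, and the benzoxetene alkoxide opens to the ketone and the C8a phenoxide, so that O1–C8a and C4–C4a are both made. The closest known reaction type is the fluoride-promoted insertion of arynes into the C–O bond of carboxylic acids, which gives ortho-hydroxyaryl ketones. No ring of the target is closed and no stereocentre is created. The selectivity needed is regioselective addition to the unsymmetrical aryne, and the electron-withdrawing C5 oxygen beside the triple bond secures it by polarising and distorting the aryne so that the nucleophile enters at the distal carbon and the charge develops next to oxygen. Because 14 descends from a symmetric phenol with the prenyl group locked between the two protected oxygens, the phenol set free can only be O1, and the 6-prenyl versus 8-prenyl question does not arise. The enolisable C3 centre is safe under the hot, basic conditions because the trans-dioxolane is the thermodynamically preferred epimer.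

Step 15
Reactants: 28 [(4R,5S)-5-[3-geranyl-2,4-bis(methoxymethoxy)phenyl]-2,2-dimethyl-1,3-dioxolan-4-yl][6-hydroxy-2,4-bis(methoxymethoxy)-3-prenylphenyl]methanone
Product: 29 (2R,3S)-3-[3-geranyl-2,4-bis(methoxymethoxy)phenyl]-2,3-dihydroxy-1-[6-hydroxy-2,4-bis(methoxymethoxy)-3-prenylphenyl]propan-1-one
Conditions: AcOH/THF/H2O (3:1:1), 45 °C
Reagents that add atoms: none
Why: Acid-catalysed ketal hydrolysis: the isopropylidene ketal ionises to a tertiary oxocarbenium ion far more readily than the formaldehyde-derived aryl acetals do, so weak aqueous acid should free the syn-diol while the four MOM ethers, the alkenes and both stereocentres stay intact.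

Step 16
Reactants: 29 (2R,3S)-3-[3-geranyl-2,4-bis(methoxymethoxy)phenyl]-2,3-dihydroxy-1-[6-hydroxy-2,4-bis(methoxymethoxy)-3-prenylphenyl]propan-1-one
Product: 30 (2R,3R)-2-[3-geranyl-2,4-bis(methoxymethoxy)phenyl]-3-hydroxy-5,7-bis(methoxymethoxy)-6-prenylchroman-4-one
Conditions: PPh3 (1.5 equiv), DIAD (1.5 equiv), THF, 0 °C to rt
Reagents that add atoms: none
Why: Intramolecular Mitsunobu etherification: the acidic C8a phenol beside the carbonyl is the pronucleophile and displaces the oxyphosphonium of the benzylic alcohol in a 6-exo-tet SN2 closure, which inverts C2 to R and gives the 2,3-trans ring C, while the less reactive C3 hydroxyl next to the carbonyl keeps its configuration.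

Step 17
Reactants: 30 (2R,3R)-2-[3-geranyl-2,4-bis(methoxymethoxy)phenyl]-3-hydroxy-5,7-bis(methoxymethoxy)-6-prenylchroman-4-one
Product: 31 (2R,3R)-2-(3-geranyl-2,4-dihydroxyphenyl)-3,5,7-trihydroxy-6-prenylchroman-4-one (CNP0166115.1)
Conditions: HCl (1.25 M in MeOH), 40 °C
Reagents that add atoms: none
Why: Acid-catalysed transacetalisation to methanol should remove the four aryl MOM ethers under the mild conditions customary for prenylated flavonoids, and the trans ring C is the stable arrangement, so C2 and C3 are not endangered.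

Compound list

1 | phloroglucinol | Oc1cc(O)cc(O)c1 | starting material
2 | 3,5-bis(methoxymethoxy)phenol | COCOc1cc(O)cc(OCOC)c1 | intermediate
3 | triisopropyl[3,5-bis(methoxymethoxy)phenoxy]silane | COCOc1cc(O[Si](C(C)C)(C(C)C)C(C)C)cc(OCOC)c1 | intermediate
4 | prenyl bromide (1-bromo-3-methylbut-2-ene) | CC(C)=CCBr | starting material
5 | [2,6-bis(methoxymethoxy)-4-(triisopropylsilyloxy)phenyl]lithium | [Li]c1c(OCOC)cc(O[Si](C(C)C)(C(C)C)C(C)C)cc1OCOC | intermediate
6 | triisopropyl[3,5-bis(methoxymethoxy)-4-prenylphenoxy]silane | COCOc1cc(O[Si](C(C)C)(C(C)C)C(C)C)cc(OCOC)c1CC=C(C)C | intermediate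
7 | 3,5-bis(methoxymethoxy)-4-prenylphenol | COCOc1cc(O)cc(OCOC)c1CC=C(C)C | intermediate
8 | 3,5-bis(methoxymethoxy)-4-prenylphenyl N-isopropylcarbamate | COCOc1cc(OC(=O)NC(C)C)cc(OCOC)c1CC=C(C)C | intermediate
9 | 3,5-bis(methoxymethoxy)-4-prenylphenyl N-isopropyl-N-(trimethylsilyl)carbamate | COCOc1cc(OC(=O)N(C(C)C)[Si](C)(C)C)cc(OCOC)c1CC=C(C)C | intermediate
10 | [6-[isopropyl(trimethylsilyl)carbamoyloxy]-2,4-bis(methoxymethoxy)-3-prenylphenyl]lithium | [Li]c1c(OC(=O)N(C(C)C)[Si](C)(C)C)cc(OCOC)c(CC=C(C)C)c1OCOC | intermediate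
11 | 3,5-bis(methoxymethoxy)-4-prenyl-2-(trimethylsilyl)phenyl N-isopropyl-N-(trimethylsilyl)carbamate | C[Si](C)(C)c1c(OC(=O)N(C(C)C)[Si](C)(C)C)cc(OCOC)c(CC=C(C)C)c1OCOC | intermediate
12 | 3,5-bis(methoxymethoxy)-4-prenyl-2-(trimethylsilyl)phenyl N-isopropylcarbamate | C[Si](C)(C)c1c(OC(=O)NC(C)C)cc(OCOC)c(CC=C(C)C)c1OCOC | intermediate
13 | 3,5-bis(methoxymethoxy)-4-prenyl-2-(trimethylsilyl)phenol | C[Si](C)(C)c1c(O)cc(OCOC)c(CC=C(C)C)c1OCOC | intermediate
14 | 3,5-bis(methoxymethoxy)-4-prenyl-2-(trimethylsilyl)phenyl trifluoromethanesulfonate | C[Si](C)(C)c1c(OS(=O)(=O)C(F)(F)F)cc(OCOC)c(CC=C(C)C)c1OCOC | intermediate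
15 | resorcinol | Oc1cccc(O)c1 | starting material
16 | 1,3-bis(methoxymethoxy)benzene | COCOc1cccc(OCOC)c1 | intermediate
17 | geranyl bromide | CC(C)=CCC/C(C)=C/CBr | starting material
18 | [2,6-bis(methoxymethoxy)phenyl]lithium | [Li]c1c(OCOC)cccc1OCOC | intermediate
19 | 2-geranyl-1,3-bis(methoxymethoxy)benzene | CC(C)=CCC/C(C)=C/Cc1c(OCOC)cccc1OCOC | intermediate
20 | dimethyl (4R,5R)-2,2-dimethyl-1,3-dioxolane-4,5-dicarboxylate (L-tartrate acetonide) | COC(=O)[C@@H]1OC(C)(C)O[C@H]1C(=O)OC | starting material
21 | (4R,5R)-5-(methoxycarbonyl)-2,2-dimethyl-1,3-dioxolane-4-carboxylic acid | COC(=O)[C@@H]1OC(C)(C)O[C@H]1C(=O)O | intermediate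
22 | 4-(1,3-dioxoisoindolin-2-yl) 5-methyl (4R,5R)-2,2-dimethyl-1,3-dioxolane-4,5-dicarboxylate | COC(=O)[C@@H]1OC(C)(C)O[C@H]1C(=O)ON2C(=O)c3ccccc3C2=O | intermediate
23 | [3-geranyl-2,4-bis(methoxymethoxy)phenyl]lithium | CC(C)=CCC/C(C)=C/Cc1c(OCOC)ccc([Li])c1OCOC | intermediate
24 | [3-geranyl-2,4-bis(methoxymethoxy)phenyl]zinc chloride | CC(C)=CCC/C(C)=C/Cc1c(OCOC)ccc([Zn]Cl)c1OCOC | intermediate
25 | methyl (4R,5S)-5-[3-geranyl-2,4-bis(methoxymethoxy)phenyl]-2,2-dimethyl-1,3-dioxolane-4-carboxylate | CC(C)=CCC/C(C)=C/Cc1c(OCOC)ccc([C@@H]2OC(C)(C)O[C@H]2C(=O)OC)c1OCOC | intermediate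
26 | (4R,5S)-5-[3-geranyl-2,4-bis(methoxymethoxy)phenyl]-2,2-dimethyl-1,3-dioxolane-4-carboxylic acid | CC(C)=CCC/C(C)=C/Cc1c(OCOC)ccc([C@@H]2OC(C)(C)O[C@H]2C(=O)O)c1OCOC | intermediate
27 | 3,5-bis(methoxymethoxy)-4-prenylbenzyne | COCOC1=C(CC=C(C)C)C(OCOC)=CC#C1 | intermediate
28 | [(4R,5S)-5-[3-geranyl-2,4-bis(methoxymethoxy)phenyl]-2,2-dimethyl-1,3-dioxolan-4-yl][6-hydroxy-2,4-bis(methoxymethoxy)-3-prenylphenyl]methanone | CC(C)=CCC/C(C)=C/Cc1c(OCOC)ccc([C@@H]2OC(C)(C)O[C@H]2C(=O)c3c(O)cc(OCOC)c(CC=C(C)C)c3OCOC)c1OCOC | intermediate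
29 | (2R,3S)-3-[3-geranyl-2,4-bis(methoxymethoxy)phenyl]-2,3-dihydroxy-1-[6-hydroxy-2,4-bis(methoxymethoxy)-3-prenylphenyl]propan-1-one | CC(C)=CCC/C(C)=C/Cc1c(OCOC)ccc([C@H](O)[C@@H](O)C(=O)c2c(O)cc(OCOC)c(CC=C(C)C)c2OCOC)c1OCOC | intermediate
30 | (2R,3R)-2-[3-geranyl-2,4-bis(methoxymethoxy)phenyl]-3-hydroxy-5,7-bis(methoxymethoxy)-6-prenylchroman-4-one | CC(C)=CCC/C(C)=C/Cc1c(OCOC)ccc([C@H]2Oc3cc(OCOC)c(CC=C(C)C)c(OCOC)c3C(=O)[C@@H]2O)c1OCOC | intermediate
31 | (2R,3R)-2-(3-geranyl-2,4-dihydroxyphenyl)-3,5,7-trihydroxy-6-prenylchroman-4-one (CNP0166115.1) | CC(C)=CCC/C(C)=C/Cc1c(O)ccc([C@H]2Oc3cc(O)c(CC=C(C)C)c(O)c3C(=O)[C@@H]2O)c1O | target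

Total step count: 17. Longest linear sequence: 11 steps (steps 1 to 7, then 14 to 17).

Steps most likely to fail

Step 14. The C4a aryl anion may be protonated before it reaches the ester carbonyl, which would leave the O-aryl ester. The aryne may also be consumed by ene reactions with the trisubstituted alkenes, or the product phenoxide may add to a second aryne. The fallback sets out from 8 and 26 and comes back at 28; it makes the same two bonds stepwise by an anionic Fries-type acyl shift triggered by halogen–lithium exchange. Carbamate 8 would be metalated as in step 6 (through 9 and 10) and the anion quenched with iodine to give 2-iodo-3,5-bis(methoxymethoxy)-4-prenylphenyl N-isopropylcarbamate F1. DBU and Et2NH in MeCN would free 2-iodo-3,5-bis(methoxymethoxy)-4-prenylphenol F2. Esterification with acid 26 (EDC·HCl, DMAP, CH2Cl2) would give 2-iodo-3,5-bis(methoxymethoxy)-4-prenylphenyl (4R,5S)-5-[3-geranyl-2,4-bis(methoxymethoxy)phenyl]-2,2-dimethyl-1,3-dioxolane-4-carboxylate F3. n-BuLi in THF at −100 °C should exchange iodine for lithium faster than it adds to the ester, and the ortho-lithiated ester should rearrange to the phenoxide of 28.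

Step 12. Transmetalation of the ortho-substituted arylzinc to nickel may be slow, so that the redox-active ester is reduced to the decarboxylated dioxolane or the arylzinc homocouples. The fallback sets out from 19 and comes back at 26; it builds the two stereocentres by an auxiliary-controlled syn-glycolate aldol reaction. Aryllithium 23, made as in step 12, would be quenched with DMF to give 3-geranyl-2,4-bis(methoxymethoxy)benzaldehyde F4. Commercial (R)-4-benzyloxazolidin-2-one would be N-acylated (n-BuLi, then (4-methoxybenzyloxy)acetyl chloride) to (R)-4-benzyl-3-[(4-methoxybenzyloxy)acetyl]oxazolidin-2-one F5. The Evans boron aldol reaction of F5 with F4 (Bu2BOTf, iPr2NEt, CH2Cl2, −78 to 0 °C) should give (4R)-4-benzyl-3-[(2R,3S)-3-[3-geranyl-2,4-bis(methoxymethoxy)phenyl]-3-hydroxy-2-(4-methoxybenzyloxy)propanoyl]oxazolidin-2-one F6, with both centres set by the Z-boron enolate in a chair transition state on the face away from the benzyl group. Buffered DDQ (CH2Cl2, pH 7 buffer, 0 °C) would remove the 4-methoxybenzyl group to give (4R)-4-benzyl-3-[(2R,3S)-3-[3-geranyl-2,4-bis(methoxymethoxy)phenyl]-2,3-dihydroxypropanoyl]oxazolidin-2-one F7. 2,2-Dimethoxypropane with PPTS would give (4R)-4-benzyl-3-[(4R,5S)-5-[3-geranyl-2,4-bis(methoxymethoxy)phenyl]-2,2-dimethyl-1,3-dioxolane-4-carbonyl]oxazolidin-2-one F8. LiOH and H2O2 in THF/H2O at 0 °C would then release acid 26.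

Step 16. The C3 hydroxyl may be activated in place of the benzylic one, leading to epoxide formation or five-membered ring closure, or the electron-rich benzylic oxyphosphonium may ionise and lose stereospecificity. The fallback sets out from 29 and comes back at 30; it closes ring C by acid-catalysed cyclodehydration through the benzylic cation instead of by redox condensation. Diol 29 would be treated with catalytic camphorsulfonic acid in CH2Cl2 over 4 Å molecular sieves at 0 °C to rt. The 2,4-dioxygenated ring B stabilises the cation, the free C8a phenol captures it, and the 2,3-trans product with both substituents equatorial should prevail under thermodynamic control, while aryl MOM ethers persist in the absence of a nucleophilic solvent. This fallback makes no new compound (F0).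

Further compounds

F1 | step 14 | 2-iodo-3,5-bis(methoxymethoxy)-4-prenylphenyl N-isopropylcarbamate | COCOc1cc(OC(=O)NC(C)C)c(I)c(OCOC)c1CC=C(C)C
F2 | step 14 | 2-iodo-3,5-bis(methoxymethoxy)-4-prenylphenol | COCOc1cc(O)c(I)c(OCOC)c1CC=C(C)C
F3 | step 14 | 2-iodo-3,5-bis(methoxymethoxy)-4-prenylphenyl (4R,5S)-5-[3-geranyl-2,4-bis(methoxymethoxy)phenyl]-2,2-dimethyl-1,3-dioxolane-4-carboxylate | CC(C)=CCC/C(C)=C/Cc1c(OCOC)ccc([C@@H]2OC(C)(C)O[C@H]2C(=O)Oc3cc(OCOC)c(CC=C(C)C)c(OCOC)c3I)c1OCOC
F4 | step 12 | 3-geranyl-2,4-bis(methoxymethoxy)benzaldehyde | CC(C)=CCC/C(C)=C/Cc1c(OCOC)ccc(C=O)c1OCOC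
F5 | step 12 | (R)-4-benzyl-3-[(4-methoxybenzyloxy)acetyl]oxazolidin-2-one | COc1ccc(COCC(=O)N2[C@H](Cc3ccccc3)COC2=O)cc1
F6 | step 12 | (4R)-4-benzyl-3-[(2R,3S)-3-[3-geranyl-2,4-bis(methoxymethoxy)phenyl]-3-hydroxy-2-(4-methoxybenzyloxy)propanoyl]oxazolidin-2-one | CC(C)=CCC/C(C)=C/Cc1c(OCOC)ccc([C@H](O)[C@@H](OCc2ccc(OC)cc2)C(=O)N3[C@H](Cc4ccccc4)COC3=O)c1OCOC
F7 | step 12 | (4R)-4-benzyl-3-[(2R,3S)-3-[3-geranyl-2,4-bis(methoxymethoxy)phenyl]-2,3-dihydroxypropanoyl]oxazolidin-2-one | CC(C)=CCC/C(C)=C/Cc1c(OCOC)ccc([C@H](O)[C@@H](O)C(=O)N3[C@H](Cc4ccccc4)COC3=O)c1OCOC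
F8 | step 12 | (4R)-4-benzyl-3-[(4R,5S)-5-[3-geranyl-2,4-bis(methoxymethoxy)phenyl]-2,2-dimethyl-1,3-dioxolane-4-carbonyl]oxazolidin-2-one | CC(C)=CCC/C(C)=C/Cc1c(OCOC)ccc([C@@H]2OC(C)(C)O[C@H]2C(=O)N3[C@H](Cc4ccccc4)COC3=O)c1OCOC
F0 | step 16 | none | none
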